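The retrosynthesis first removes the O-protecting groups. It then cuts the pyranone of the apigenin unit (double-primed locants) at O1''–C2'' and C4''–C4a'', and its carbocyclic ring A at C8''–C8a'', C6''–C7'' and C4a''–C8a''. The 6–8'' biaryl bond is never cut.
Enabling feature: C8'' sits between C7''–O and C8a''–O with C5''–O para to it, so ring A is a 2-arylphloroglucinol. An aryl silyl ynol ether and a 3-alkoxycyclobutenone give exactly this pattern, with the future O1'' as the only free hydroxyl.
Forward: acacetin supplies rings A, B and C of the 4'-methoxyflavone unit. C6 is iodinated and alkynylated, and the alkyne terminus is oxidised to the triisopropylsilyl ynol ether.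
Benzannulation with 3-(benzyloxy)cyclobutenone grows apigenin ring A on the two former alkyne carbons. Iodination at C4a'' and a carbonylative alkyne annulation then add ring C together with ring B.
Fluoride and BCl3 free the five hydroxyls and leave the 4'-methyl ether in place.
Stereochemistry: the target has no stereocentre and the route leaves none.

Key step: step 8

Assumption: the SMILES gives no descriptor for the hindered 6–8'' axis, so the atropisomers are not differentiated and the biaryl is made as the racemate.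

Step 1
Reactants: 1 acacetin
Product: 2 7-(benzyloxy)-5-hydroxy-4'-methoxyflavone
Conditions: BnBr (1.1 equiv), K2CO3, acetone, reflux
Reagents that add atoms: benzyl bromide, BrCc1ccccc1
Why: Williamson etherification; the 7-OH is the acidic, unhindered phenol, whereas the 5-OH is locked in a hydrogen bond to the C4 carbonyl and stays free with about one equivalent of halide.

Step 2
Reactants: 2 7-(benzyloxy)-5-hydroxy-4'-methoxyflavone
Product: 3 7-(benzyloxy)-5-hydroxy-6-iodo-4'-methoxyflavone
Conditions: BnMe3N·ICl2 (1.1 equiv), CaCO3, CH2Cl2–MeOH, rt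
Reagents that add atoms: benzyltrimethylammonium dichloroiodate, C[N+](C)(C)Cc1ccccc1.Cl[I-]Cl
Why: Electrophilic aromatic iodination; with the 5-OH free and O7 alkylated, this buffered iodine monochloride carrier is known to attack 5,7-dioxygenated flavones at C6, ortho to the chelated phenol, and not at C8.

Step 3
Reactants: 3 7-(benzyloxy)-5-hydroxy-6-iodo-4'-methoxyflavone
Product: 4 5,7-bis(benzyloxy)-6-iodo-4'-methoxyflavone
Conditions: BnBr (1.5 equiv), K2CO3, DMF, 60 °C
Reagents that add atoms: benzyl bromide, BrCc1ccccc1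
Why: Williamson etherification under more forcing conditions breaks the chelate and caps the last acidic proton before the organometallic steps, and the aryl iodide and the pyranone are inert to carbonate.

Step 4
Reactants: 4 5,7-bis(benzyloxy)-6-iodo-4'-methoxyflavone; 5 ethynyltrimethylsilane
Product: 6 5,7-bis(benzyloxy)-4'-methoxy-6-[(trimethylsilyl)ethynyl]flavone
Conditions: PdCl2(PPh3)2 (5 mol %), CuI (10 mol %), Et3N–DMF, 70 °C
Reagents that add atoms: none
Why: Sonogashira coupling; an aryl iodide flanked by two alkoxy groups still undergoes oxidative addition, the linear alkyne tolerates the crowding, and the flavone is a spectator.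

Step 5
Reactants: 6 5,7-bis(benzyloxy)-4'-methoxy-6-[(trimethylsilyl)ethynyl]flavone
Product: 7 5,7-bis(benzyloxy)-6-ethynyl-4'-methoxyflavone
Conditions: K2CO3 (0.2 equiv), MeOH–CH2Cl2, rt
Reagents that add atoms: none
Why: Base-catalysed protodesilylation of an alkynylsilane by methanolysis is mild enough to leave the flavone and the benzyl ethers untouched.

Step 6
Reactants: 7 5,7-bis(benzyloxy)-6-ethynyl-4'-methoxyflavone
Product: 10 5,7-bis(benzyloxy)-4'-methoxy-6-[(triisopropylsilyloxy)ethynyl]flavone, via lithium acetylide 8 (not isolated), via lithium ynolate 9 (not isolated)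
Conditions: LiN(SiMe3)2 (1.1 equiv), THF, −78 °C; add to t-BuOOLi [t-BuOOH + LiN(SiMe3)2, THF, −78 °C]; −78 → 0 °C; TIPSOTf (1.2 equiv), −78 → 0 °C; Et3N-deactivated silica
Reagents that add atoms: tert-butyl hydroperoxide, CC(C)(C)OO; triisopropylsilyl trifluoromethanesulfonate, CC(C)[Si](OS(=O)(=O)C(F)(F)F)(C(C)C)C(C)C
Why: Oxenoid oxidation of a lithium acetylide by lithium tert-butyl peroxide followed by O-silylation of the ynolate with the bulky triflate is the standard entry to triisopropylsilyl ynol ethers; the non-nucleophilic amide metalates the arylacetylene without adding to the pyranone, and 2-arylchromones resist nucleophilic (Weitz–Scheffer type) peroxide attack.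

Step 7
Reactants: 11 3-ethoxycyclobut-2-en-1-one
Product: 12 3-(benzyloxy)cyclobut-2-en-1-one
Conditions: BnOH (3 equiv), p-TsOH·H2O (5 mol %), toluene, 40 °C, reduced pressure (removal of EtOH)
Reagents that add atoms: benzyl alcohol, OCc1ccccc1
Why: Acid-catalysed addition–elimination at the β-carbon of a vinylogous ester (transetherification) is driven by removal of ethanol and is run well below the temperature at which the four-membered ring opens.

Step 8
Reactants: 10 5,7-bis(benzyloxy)-4'-methoxy-6-[(triisopropylsilyloxy)ethynyl]flavone; 12 3-(benzyloxy)cyclobut-2-en-1-one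
Product: 17 5-(benzyloxy)-2-[5,7-bis(benzyloxy)-4'-methoxyflavon-6-yl]-3-(triisopropylsilyloxy)phenol, via vinylketene 13 (not isolated), via vinylcyclobutenone 14 (not isolated), via dienylketene 15 (not isolated), via cyclohexadienone 16 (not isolated)
Conditions: 12 (1.5–2 equiv, in portions), toluene (0.2 M), sealed tube, 120 °C
Reagents that add atoms: none
Why: Danheiser benzannulation: on heating, 12 opens by four-electron electrocyclic cleavage of its C1–C4 bond to alkoxyvinylketene 13, which the electron-rich alkyne 10 intercepts in a [2+2] cycloaddition that makes C8''–C8a'' and C6''–C7'' and gives vinylcyclobutenone 14. Under the same heating 14 reopens to dienylketene 15, whose six-electron electrocyclisation joins the ketene carbon to the terminal methylene (C8a''–C4a''), so the single new ring, carbocyclic ring A of the apigenin unit, closes pericyclically, and enolisation of dienone 16 gives phenol 17. The closest known chemistry is the reaction of cyclobutenones with triisopropylsilyloxyalkynes to give resorcinol monosilyl ethers; here the 3-alkoxy group only adds the third oxygen, and squarate-derived 3-alkoxycyclobutenones show that such vinylogous esters open in this temperature range. The one selectivity needed is the orientation of the [2+2] step, and the polarisation of the ynol ether fixes it: the nucleophilic, aryl-bearing carbon β to oxygen attacks the ketene carbonyl carbon, so the new hydroxyl ends next to the biaryl carbon and the OTIPS group on its other side. No stereocentre remains in 17, and the tetra-ortho-substituted 6–8'' bond is simply the former aryl–alkyne bond. Portionwise addition of 12 offsets ketene dimerisation, and the bulk of the triisopropylsilyl group slows the silyl shift of 10 to a silylketene.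

Step 9
Reactants: 17 5-(benzyloxy)-2-[5,7-bis(benzyloxy)-4'-methoxyflavon-6-yl]-3-(triisopropylsilyloxy)phenol
Product: 18 3-(benzyloxy)-6-[5,7-bis(benzyloxy)-4'-methoxyflavon-6-yl]-2-iodo-5-(triisopropylsilyloxy)phenol
Conditions: NIS (1.0 equiv), CH2Cl2, −20 → 0 °C, dark
Reagents that add atoms: N-iodosuccinimide, O=C1CCC(=O)N1I
Why: Electrophilic iodination of a phloroglucinol-type phenol; this ring is far more nucleophilic than any flavone ring, and of its two free carbons C4a'' (between OH and OBn) is accessible while C6'' is shielded by the adjacent triisopropylsilyloxy group.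

Step 10
Reactants: 18 3-(benzyloxy)-6-[5,7-bis(benzyloxy)-4'-methoxyflavon-6-yl]-2-iodo-5-(triisopropylsilyloxy)phenol; 19 1-(benzyloxy)-4-ethynylbenzene
Product: 21 5,7,5'',4'''-tetrakis(benzyloxy)-4'-methoxy-7''-(triisopropylsilyloxy)-6,8''-biflavone, via alkynone 20 (not isolated)
Conditions: PdCl2(dppf) (5 mol %), CO (10 bar), Et2NH–THF, 90 °C
Reagents that add atoms: carbon monoxide, [C-]#[O+]
Why: Carbonylative Sonogashira coupling with in situ annulation is an established flavone synthesis from o-iodophenols: oxidative addition at C4a''–I, CO insertion and alkynylation give alkynone 20, which in the secondary-amine medium closes 6-endo through O1'' onto the aryl-bearing alkyne carbon instead of 5-exo to an aurone, and conditions that produce a flavone also spare the flavone already present.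

Step 11
Reactants: 21 5,7,5'',4'''-tetrakis(benzyloxy)-4'-methoxy-7''-(triisopropylsilyloxy)-6,8''-biflavone
Product: 22 5,7,5'',4'''-tetrakis(benzyloxy)-7''-hydroxy-4'-methoxy-6,8''-biflavone
Conditions: Bu4NF (1.2 equiv), AcOH (1.2 equiv), THF, 0 °C
Reagents that add atoms: none
Why: Fluoride cleavage of an aryl silyl ether is fast here because the 7''-phenoxide is a vinylogous carboxylate leaving group, and acetic acid buffers the medium.

Step 12
Reactants: 22 5,7,5'',4'''-tetrakis(benzyloxy)-7''-hydroxy-4'-methoxy-6,8''-biflavone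
Product: 23 5,7,5'',7'',4'''-pentahydroxy-4'-methoxy-6,8''-biflavone (CNP0302154.0)
Conditions: BCl3 (10 equiv), C6HMe5 (12 equiv), CH2Cl2, −78 → −20 °C; then H2O
Reagents that add atoms: none
Why: Lewis-acid debenzylation with a non-basic cation scavenger; BCl3 cleaves the two chelated peri-benzyl ethers and the two remaining ones at low temperature, pentamethylbenzene traps the benzyl cations before they C-benzylate the phloroglucinol rings, and the unchelated 4'-methyl ether is not attacked by BCl3 under these conditions.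

Compound list
1 | acacetin (5,7-dihydroxy-4'-methoxyflavone) | COc1ccc(cc1)-c1cc(=O)c2c(O)cc(O)cc2o1 | starting material
2 | 7-(benzyloxy)-5-hydroxy-4'-methoxyflavone | COc1ccc(cc1)-c1cc(=O)c2c(O)cc(OCc3ccccc3)cc2o1 | intermediate
3 | 7-(benzyloxy)-5-hydroxy-6-iodo-4'-methoxyflavone | COc1ccc(cc1)-c1cc(=O)c2c(O)c(I)c(OCc3ccccc3)cc2o1 | intermediate
4 | 5,7-bis(benzyloxy)-6-iodo-4'-methoxyflavone | COc1ccc(cc1)-c1cc(=O)c2c(OCc3ccccc3)c(I)c(OCc3ccccc3)cc2o1 | intermediate
5 | ethynyltrimethylsilane | C#C[Si](C)(C)C | starting material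
6 | 5,7-bis(benzyloxy)-4'-methoxy-6-[(trimethylsilyl)ethynyl]flavone | COc1ccc(cc1)-c1cc(=O)c2c(OCc3ccccc3)c(C#C[Si](C)(C)C)c(OCc3ccccc3)cc2o1 | intermediate
7 | 5,7-bis(benzyloxy)-6-ethynyl-4'-methoxyflavone | COc1ccc(cc1)-c1cc(=O)c2c(OCc3ccccc3)c(C#C)c(OCc3ccccc3)cc2o1 | intermediate
8 | lithium acetylide of 7 | COc1ccc(cc1)-c1cc(=O)c2c(OCc3ccccc3)c(C#C[Li])c(OCc3ccccc3)cc2o1 | intermediate
9 | lithium 2-[5,7-bis(benzyloxy)-4'-methoxyflavon-6-yl]ethynolate | COc1ccc(cc1)-c1cc(=O)c2c(OCc3ccccc3)c(C#CO[Li])c(OCc3ccccc3)cc2o1 | intermediate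
10 | 5,7-bis(benzyloxy)-4'-methoxy-6-[(triisopropylsilyloxy)ethynyl]flavone | COc1ccc(cc1)-c1cc(=O)c2c(OCc3ccccc3)c(C#CO[Si](C(C)C)(C(C)C)C(C)C)c(OCc3ccccc3)cc2o1 | intermediate
11 | 3-ethoxycyclobut-2-en-1-one | CCOC1=CC(=O)C1 | starting material
12 | 3-(benzyloxy)cyclobut-2-en-1-one | O=C1C=C(OCc2ccccc2)C1 | intermediate
13 | 3-(benzyloxy)buta-1,3-dien-1-one ([1-(benzyloxy)ethenyl]ketene) | O=C=CC(=C)OCc1ccccc1 | intermediate
14 | 4-[1-(benzyloxy)ethenyl]-2-[5,7-bis(benzyloxy)-4'-methoxyflavon-6-yl]-3-(triisopropylsilyloxy)cyclobut-2-en-1-one (racemic, transient) | COc1ccc(cc1)-c1cc(=O)c2c(OCc3ccccc3)c(C3=C(O[Si](C(C)C)(C(C)C)C(C)C)C(C(=C)OCc4ccccc4)C3=O)c(OCc3ccccc3)cc2o1 | intermediate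
15 | 5-(benzyloxy)-2-[5,7-bis(benzyloxy)-4'-methoxyflavon-6-yl]-3-(triisopropylsilyloxy)hexa-1,3,5-trien-1-one (ketene end and alkoxyvinyl end cis on C3=C4) | O=C=C(c1c(OCc2ccccc2)cc2oc(-c3ccc(OC)cc3)cc(=O)c2c1OCc1ccccc1)/C(O[Si](C(C)C)(C(C)C)C(C)C)=C\C(=C)OCc1ccccc1 | intermediate
16 | 5-(benzyloxy)-2-[5,7-bis(benzyloxy)-4'-methoxyflavon-6-yl]-3-(triisopropylsilyloxy)cyclohexa-2,4-dien-1-one | COc1ccc(cc1)-c1cc(=O)c2c(OCc3ccccc3)c(C3=C(O[Si](C(C)C)(C(C)C)C(C)C)C=C(OCc4ccccc4)CC3=O)c(OCc3ccccc3)cc2o1 | intermediate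
17 | 5-(benzyloxy)-2-[5,7-bis(benzyloxy)-4'-methoxyflavon-6-yl]-3-(triisopropylsilyloxy)phenol | COc1ccc(cc1)-c1cc(=O)c2c(OCc3ccccc3)c(-c3c(O)cc(OCc4ccccc4)cc3O[Si](C(C)C)(C(C)C)C(C)C)c(OCc3ccccc3)cc2o1 | intermediate
18 | 3-(benzyloxy)-6-[5,7-bis(benzyloxy)-4'-methoxyflavon-6-yl]-2-iodo-5-(triisopropylsilyloxy)phenol | COc1ccc(cc1)-c1cc(=O)c2c(OCc3ccccc3)c(-c3c(O)c(I)c(OCc4ccccc4)cc3O[Si](C(C)C)(C(C)C)C(C)C)c(OCc3ccccc3)cc2o1 | intermediate
19 | 1-(benzyloxy)-4-ethynylbenzene | C#Cc1ccc(OCc2ccccc2)cc1 | starting material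
20 | 1-{6-(benzyloxy)-3-[5,7-bis(benzyloxy)-4'-methoxyflavon-6-yl]-2-hydroxy-4-(triisopropylsilyloxy)phenyl}-3-[4-(benzyloxy)phenyl]prop-2-yn-1-one | COc1ccc(cc1)-c1cc(=O)c2c(OCc3ccccc3)c(-c3c(O)c(C(=O)C#Cc4ccc(OCc5ccccc5)cc4)c(OCc4ccccc4)cc3O[Si](C(C)C)(C(C)C)C(C)C)c(OCc3ccccc3)cc2o1 | intermediate
21 | 5,7,5'',4'''-tetrakis(benzyloxy)-4'-methoxy-7''-(triisopropylsilyloxy)-6,8''-biflavone | COc1ccc(cc1)-c1cc(=O)c2c(OCc3ccccc3)c(-c3c(O[Si](C(C)C)(C(C)C)C(C)C)cc(OCc4ccccc4)c4c(=O)cc(-c5ccc(OCc6ccccc6)cc5)oc34)c(OCc3ccccc3)cc2o1 | intermediate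
22 | 5,7,5'',4'''-tetrakis(benzyloxy)-7''-hydroxy-4'-methoxy-6,8''-biflavone | COc1ccc(cc1)-c1cc(=O)c2c(OCc3ccccc3)c(-c3c(O)cc(OCc4ccccc4)c4c(=O)cc(-c5ccc(OCc6ccccc6)cc5)oc34)c(OCc3ccccc3)cc2o1 | intermediate
23 | 5,7,5'',7'',4'''-pentahydroxy-4'-methoxy-6,8''-biflavone (CNP0302154.0) | COc1ccc(-c2cc(=O)c3c(O)c(-c4c(O)cc(O)c5c(=O)cc(-c6ccc(O)cc6)oc45)c(O)cc3o2)cc1 | target

Total step count: 12.
Longest linear sequence: 11 steps (steps 1–6 and 8–12, from acacetin). Step 7 is a one-step side branch.

Steps most likely to fail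

Step 8.
- **What may go wrong:** Opening of the vinylogous-ester cyclobutenone may be slower than loss of the ketene by dimerisation. The ynol ether may isomerise by silyl migration on long heating. The two ortho benzyloxy groups may retard the cycloaddition. The phenol formed may be O-acylated by surplus ketene.
- **Fallback:** The benzannulation is given up and the 6–8'' bond is made by Suzuki–Miyaura coupling. The fallback sets out from 4 and comes back to the route at 23.
- **Course:** Miyaura borylation of 4 (B2pin2, PdCl2(dppf), KOAc, dioxane) would give the flavone-6-boronic acid pinacol ester F1. Commercial apigenin would be perbenzylated (BnBr, K2CO3, DMF) to 5,7,4'-tris(benzyloxy)flavone F2. With both A-ring oxygens capped, iodination (I2, AgO2CCF3, CH2Cl2) should occur at C8 to give 5,7,4'-tris(benzyloxy)-8-iodoflavone F3. Coupling of F1 with F3 (Pd2(dba)3, SPhos, K3PO4, toluene–H2O, 100 °C) would give the pentabenzyl biflavone F4. The conditions of step 12 convert F4 into 23.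

Step 6.
- **What may go wrong:** Metalation by the amide base may be incomplete. The peroxide anion or the ynolate may attack the pyranone. Silylation may occur at carbon. The ynol ether may hydrolyse during isolation.
- **Fallback:** The benzannulation is kept, but the oxygen on the alkyne is bought in with an alkyl ynol ether made away from the flavone and attached by cross-coupling. The fallback sets out from 4 and comes back at 23.
- **Making the ynol ether:** 1-Adamantanol, KH and trichloroethylene would give the dichlorovinyl ether F5. Treatment with n-BuLi (2.2 equiv) and then ZnCl2 would give the (adamantyloxy)ethynylzinc chloride F6. Negishi coupling of F6 with 4 (Pd(PPh3)4, THF, 50 °C) would give the 6-[(1-adamantyloxy)ethynyl]flavone F7.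
- **Why adamantyl:** The bridgehead alkyl group cannot leave by a retro-ene path, which would need a bridgehead alkene, and it cannot shift sigmatropically. It should therefore survive the heating.
- **Remaining steps:** F7 with 12 under the conditions of step 8 would give the adamantyloxy phenol F8. The conditions of step 9 would give the iodophenol F9, and those of step 10 the adamantyl-protected biflavone F10. The BCl3 treatment of step 12 removes the tertiary ether together with the benzyl groups, so the fluoride step is not needed.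

Step 10.
- **What may go wrong:** Non-carbonylative alkynylation followed by closure to a benzofuran may compete. So may 5-exo closure, capture of the acylpalladium species by the amine, and slow oxidative addition at the doubly flanked iodide.
- **Fallback:** The pyranone is built stepwise through an o-hydroxyacetophenone and a 1,3-diketone. The fallback sets out from 18 and comes back at 21.
- **Course:** Stille coupling with tributyl(1-ethoxyvinyl)stannane (PdCl2(PPh3)2, dioxane, 90 °C) would give the aryl enol ether F11. Dilute HCl in THF hydrolyses F11 to the o-hydroxyacetophenone F12. Treatment with LiN(SiMe3)2 (3.5 equiv, THF, −78 °C) and then 4-(benzyloxy)benzoyl chloride aroylates the methyl carbon directly, the one-flask counterpart of the Baker–Venkataraman transfer, to give the 1,3-diketone F13. Cyclodehydration (p-TsOH, toluene, 80 °C) closes O1''–C2'' to 21.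

Further compounds
F1 | step 8 | 5,7-bis(benzyloxy)-4'-methoxy-6-(4,4,5,5-tetramethyl-1,3,2-dioxaborolan-2-yl)flavone | COc1ccc(cc1)-c1cc(=O)c2c(OCc3ccccc3)c(B3OC(C)(C)C(C)(C)O3)c(OCc3ccccc3)cc2o1
F2 | step 8 | 5,7,4'-tris(benzyloxy)flavone | O=c1cc(-c2ccc(OCc3ccccc3)cc2)oc2cc(OCc3ccccc3)cc(OCc3ccccc3)c12
F3 | step 8 | 5,7,4'-tris(benzyloxy)-8-iodoflavone | O=c1cc(-c2ccc(OCc3ccccc3)cc2)oc2c(I)c(OCc3ccccc3)cc(OCc3ccccc3)c12
F4 | step 8 | 5,7,5'',7'',4'''-pentakis(benzyloxy)-4'-methoxy-6,8''-biflavone | COc1ccc(cc1)-c1cc(=O)c2c(OCc3ccccc3)c(-c3c(OCc4ccccc4)cc(OCc4ccccc4)c4c(=O)cc(-c5ccc(OCc6ccccc6)cc5)oc34)c(OCc3ccccc3)cc2o1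
F5 | step 6 | 1-{[(E)-1,2-dichloroethenyl]oxy}adamantane | Cl/C=C(/Cl)OC12CC3CC(CC(C3)C1)C2
F6 | step 6 | [(1-adamantyloxy)ethynyl]zinc chloride | Cl[Zn]C#COC12CC3CC(CC(C3)C1)C2
F7 | step 6 | 6-[(1-adamantyloxy)ethynyl]-5,7-bis(benzyloxy)-4'-methoxyflavone | COc1ccc(cc1)-c1cc(=O)c2c(OCc3ccccc3)c(C#COC34CC5CC(CC(C5)C3)C4)c(OCc3ccccc3)cc2o1
F8 | step 6 | 3-(1-adamantyloxy)-5-(benzyloxy)-2-[5,7-bis(benzyloxy)-4'-methoxyflavon-6-yl]phenol | COc1ccc(cc1)-c1cc(=O)c2c(OCc3ccccc3)c(-c3c(O)cc(OCc4ccccc4)cc3OC34CC5CC(CC(C5)C3)C4)c(OCc3ccccc3)cc2o1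
F9 | step 6 | 5-(1-adamantyloxy)-3-(benzyloxy)-6-[5,7-bis(benzyloxy)-4'-methoxyflavon-6-yl]-2-iodophenol | COc1ccc(cc1)-c1cc(=O)c2c(OCc3ccccc3)c(-c3c(O)c(I)c(OCc4ccccc4)cc3OC34CC5CC(CC(C5)C3)C4)c(OCc3ccccc3)cc2o1
F10 | step 6 | 7''-(1-adamantyloxy)-5,7,5'',4'''-tetrakis(benzyloxy)-4'-methoxy-6,8''-biflavone | COc1ccc(cc1)-c1cc(=O)c2c(OCc3ccccc3)c(-c3c(OC45CC6CC(CC(C6)C4)C5)cc(OCc4ccccc4)c4c(=O)cc(-c5ccc(OCc6ccccc6)cc5)oc34)c(OCc3ccccc3)cc2o1
F11 | step 10 | 3-(benzyloxy)-6-[5,7-bis(benzyloxy)-4'-methoxyflavon-6-yl]-2-(1-ethoxyethenyl)-5-(triisopropylsilyloxy)phenol | COc1ccc(cc1)-c1cc(=O)c2c(OCc3ccccc3)c(-c3c(O)c(C(=C)OCC)c(OCc4ccccc4)cc3O[Si](C(C)C)(C(C)C)C(C)C)c(OCc3ccccc3)cc2o1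
F12 | step 10 | 1-{6-(benzyloxy)-3-[5,7-bis(benzyloxy)-4'-methoxyflavon-6-yl]-2-hydroxy-4-(triisopropylsilyloxy)phenyl}ethan-1-one | COc1ccc(cc1)-c1cc(=O)c2c(OCc3ccccc3)c(-c3c(O)c(C(C)=O)c(OCc4ccccc4)cc3O[Si](C(C)C)(C(C)C)C(C)C)c(OCc3ccccc3)cc2o1
F13 | step 10 | 1-{6-(benzyloxy)-3-[5,7-bis(benzyloxy)-4'-methoxyflavon-6-yl]-2-hydroxy-4-(triisopropylsilyloxy)phenyl}-3-[4-(benzyloxy)phenyl]propane-1,3-dione | COc1ccc(cc1)-c1cc(=O)c2c(OCc3ccccc3)c(-c3c(O)c(C(=O)CC(=O)c4ccc(OCc5ccccc5)cc4)c(OCc4ccccc4)cc3O[Si](C(C)C)(C(C)C)C(C)C)c(OCc3ccccc3)cc2o1
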